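Enabling feature: in the seven-membered ring the oxygen on C6 faces C10 across the ring (1,4). C10 bears the one-carbon branch C18 (=CH2) and its neighbour C9 is oxygenated. A temporary O6–C10 bond turns the cycloheptane into an 8-oxabicyclo[3.2.1]octane, the adduct of a six-membered carbonyl ylide (C6=O(+)–C10(−), C9 ketone, C10 ester = C18) and a two-carbon π partner (C5, C1).
Retrosynthetic cuts, in order: C3=C4 (ring-closing metathesis); O6 re-bridged to C10 (reverse of a reductive β-iodo ether opening that makes C10=C18); C1–C2 (conjugate allylation); C10–C1 and C6–C5 together (ylide + but-3-yn-2-one, which also brings C4 and its methyl); C9–C10 (lactone + diazoacetate anion); C7–C8 (auxiliary alkylation).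
Forward: an acyclic chain is built from (S)-citronellic acid, the oxygen-bridged seven-membered ring forms in one step, the bridge is opened to the free cycloheptane, and the cyclopentene is closed last.
Stereochemistry: C11 comes from the chiral pool and C7 from the oxazolidinone. C6 (and the temporary C10 centre) follow from C7 in the cycloaddition. C9, C1 and C5 are set on the rigid bicycle: hydride from the endo side, then allyl and proton from the exo side, which gives the trans ring fusion. The E alkene comes from a selenoxide syn-elimination.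
Helpers and their removal: the ester activates the diazo carbon and ends as C18; the oxygen bridge masks O6 and serves as template; both are spent in the zinc opening (step 15).

Key step: step 8

Remark: locants are those of the target's hydroazulene skeleton (C1/C5 ring fusion, C4 methyl-bearing alkene carbon, C6 carbinol, C7 side-chain carbon, C8 CH2, C9 acetoxy carbon, C10 methylene-bearing carbon, C18 its =CH2, C11 side-chain methine). exo = on the side of the oxygen bridge. R = (2S,4E)-6-methyl-6-(triethylsilyloxy)hept-4-en-2-yl. (S)-Citronellic acid is taken as the commercial single enantiomer.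

Step 1
Reactants: 1 (S)-citronellic acid; 2 (R)-4-benzyl-1,3-oxazolidin-2-one
Product: 4 (4R)-4-benzyl-3-[(3S)-3,7-dimethyloct-6-enoyl]-1,3-oxazolidin-2-one, via mixed pivalic anhydride 3 (not isolated)
Conditions: t-BuCOCl, Et3N, THF, −20 °C; then 2, LiCl, rt
Reagents that add atoms: none
Why: Mixed-anhydride N-acylation of the oxazolidinone attaches the auxiliary without touching C11.

Step 2
Reactants: 4 N-acyl oxazolidinone
Product: 6 tert-butyl (3R,4S)-3-{[(4R)-4-benzyl-2-oxo-1,3-oxazolidin-3-yl]carbonyl}-4,8-dimethylnon-7-enoate, via sodium Z-enolate 5 (not isolated)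
Conditions: NaN(SiMe3)2, THF, −78 °C; BrCH2CO2t-Bu, −78 → −40 °C
Reagents that add atoms: tert-butyl bromoacetate, CC(C)(C)OC(=O)CBr
Why: Evans alkylation; the chelated Z-enolate 5 takes the reactive α-bromo ester on the face away from the benzyl group, which sets C7 (R) under auxiliary control and brings in C8 and C9.

Step 3
Reactants: 6 alkylated imide
Product: 8 (4R)-4-[(2S)-6-methylhept-5-en-2-yl]oxolan-2-one, via hydroxy ester 7 (not isolated)
Conditions: LiBH4, MeOH (1 equiv), Et2O, 0 °C; then TsOH·H2O (cat.), CH2Cl2, rt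
Reagents that add atoms: none
Why: Reductive removal of the auxiliary spares the tert-butyl ester, and acid-catalysed intramolecular transesterification then closes the γ-lactone without touching C7 or C11.

Step 4
Reactants: 8 lactone
Product: 11 (4R)-4-[(2S,4E)-6-hydroxy-6-methylhept-4-en-2-yl]oxolan-2-one, via hydroxy selenide 9 (not isolated), via selenoxide 10 (not isolated)
Conditions: PhSeCl, MeCN/H2O (5:1), rt; then 30% H2O2, THF, 0 °C → rt
Reagents that add atoms: water, O
Why: Markovnikov hydroxyselenation (water opens the seleniranium ion at the tertiary carbon) is followed by selenoxide syn-elimination, which can only run toward C13 and gives the E allylic tertiary alcohol at the one stage where this is the only alkene.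

Step 5
Reactants: 11 allylic alcohol lactone
Product: 12 (4R)-4-R-oxolan-2-one (triethylsilyl ether of 11)
Conditions: Et3SiOTf, 2,6-lutidine, CH2Cl2, 0 °C
Reagents that add atoms: triethylsilyl triflate, CC[Si](CC)(CC)OS(=O)(=O)C(F)(F)F
Why: Silylation with the triflate covers the hindered tertiary allylic alcohol against the carbene, iodination and acetylation steps.

Step 6
Reactants: 12 silyl ether lactone
Product: 13 ethyl (5R,6S,8E)-2-diazo-5-(hydroxymethyl)-6,10-dimethyl-3-oxo-10-(triethylsilyloxy)undec-8-enoate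
Conditions: N2CHCO2Et, LiN(i-Pr)2, THF, −78 °C; then 12, −78 °C; AcOH quench
Reagents that add atoms: ethyl diazoacetate, CCOC(=O)C=[N+]=[N-]
Why: Acylation of lithiated ethyl diazoacetate by a lactone is a known ring-opening entry to ω-hydroxy α-diazo β-keto esters; it brings in C10 and C18 with the diazo group in place and so avoids a free β-keto ester next to the later aldehyde.

Step 7
Reactants: 13 diazo alcohol
Product: 14 ethyl (5R,6S,8E)-2-diazo-5-formyl-6,10-dimethyl-3-oxo-10-(triethylsilyloxy)undec-8-enoate
Conditions: Dess–Martin periodinane, CH2Cl2, 0 °C → rt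
Reagents that add atoms: none
Why: Dess–Martin oxidation is mild enough to leave the diazo keto ester, the silyl ether and the α-stereocentre C7 untouched.

Step 8
Reactants: 14 diazo aldehyde; 15 but-3-yn-2-one
Product: 17 ethyl (1S,4R,5S)-6-acetyl-2-oxo-4-exo-R-8-oxabicyclo[3.2.1]oct-6-ene-1-carboxylate, via carbonyl ylide 16 (not isolated)
Conditions: Rh2(OAc)4 (2 mol %), 15 (5 equiv), benzene, 80 °C, 14 added over 2 h
Reagents that add atoms: none
Why: Rh2(OAc)4 takes N2 out of 14 and the formyl oxygen closes on the electrophilic carbene carbon C10 (six-membered ring by lone-pair capture, O–C10 bond) to give the push–pull ylide 16, which adds across the alkyne of 15 in a concerted suprafacial [3+2] (4π + 2π) cycloaddition that makes C10–C1 and C6–C5 together and so closes the seven-membered carbocycle and the 2,5-dihydrofuran ring at once (a [5+2] annulation in carbon count). The closest known reaction type is the tandem carbonyl ylide formation–cycloaddition of α-diazo β-keto esters bearing a tethered formyl or acyl group with alkynones and acetylenic esters. Regiochemistry is polarity-matched and sterically matched: the carbanionic terminus C10 (flanked by ketone and ester, fully substituted) bonds to the electrophilic unsubstituted alkyne CH, and the oxocarbenium terminus C6 bonds to the acyl-bearing carbon. The new stereocentres C6 and C10 are controlled by C7: the sec-alkyl chain can sit pseudoaxial beside the flat ylide at little cost (O, C9 and C10 offer no syn-axial partner) and the alkyne enters anti to it, which places the oxygen bridge and the side chain on the same face of the cycloheptane as in the target, while C10 is tied to C6 by the bridge. An alkyne removes any endo/exo question and leaves C1 and C5 sp2 for step 10. The step needs ylide closure to outrun 1,5 C–H insertion at C11–H and cyclopropenation of 15, which the nearby Lewis basic formyl oxygen, the slow addition of 14 and the excess of 15 should secure.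

Step 9
Reactants: 17 cycloadduct
Product: 18 ethyl (1S,2R,4R,5S)-6-acetyl-2-exo-hydroxy-4-exo-R-8-oxabicyclo[3.2.1]oct-6-ene-1-carboxylate
Conditions: LiBH(s-Bu)3 (1.05 equiv), THF, −78 °C; aq NH4Cl
Reagents that add atoms: none
Why: The saturated C9 ketone, activated by its α-oxygen and α-ester, should be reduced before the conjugated acetyl group; the bulky hydride should come along the equatorial path from the side of the flat etheno bridge because the exo face is closed by the syn-axial C7 side chain, giving the exo (9R) alcohol.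

Step 10
Reactants: 18 hydroxy enone
Product: 20 ethyl (1S,2R,4R,5S,6S,7S)-6-endo-acetyl-2-exo-hydroxy-7-exo-(prop-2-enyl)-4-exo-R-8-oxabicyclo[3.2.1]octane-1-carboxylate, via bis-silylated adduct 19 (not isolated)
Conditions: allylMgBr, CuBr·SMe2, Me3SiCl, THF, −78 °C; then 10% aq citric acid, THF/MeOH, 0 °C
Reagents that add atoms: allylmagnesium bromide, C=CC[Mg]Br
Why: Copper-mediated, chlorosilane-accelerated 1,4-addition delivers allyl to C1 from the convex exo face; Me3SiCl traps the enolate as 19 before it can expel the bridging oxygen, and mild acid then protonates C5 from the exo face, so allyl is exo and acetyl endo (H1 and H5 trans, as in the target).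

Step 11
Reactants: 20 allyl ketone
Product: 21 ethyl (1S,2R,4R,5S,6R,7S)-2-exo-hydroxy-6-endo-(prop-1-en-2-yl)-7-exo-(prop-2-enyl)-4-exo-R-8-oxabicyclo[3.2.1]octane-1-carboxylate
Conditions: Zn, CH2Br2, TiCl4, THF, 0 °C (aged); then 20, CH2Cl2, rt
Reagents that add atoms: dibromomethane, BrCBr
Why: Takai–Lombardo methylenation is non-basic, so the methyl ketone becomes the isopropenyl group without epimerisation at C5 or β-elimination of the bridge, and the hindered ester is left alone.

Step 12
Reactants: 21 hydroxy ester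
Product: 22 (1R,2R,4R,5S,6R,7S)-1-(hydroxymethyl)-6-endo-(prop-1-en-2-yl)-7-exo-(prop-2-enyl)-4-exo-R-8-oxabicyclo[3.2.1]octan-2-exo-ol
Conditions: LiAlH4, Et2O, 0 °C
Reagents that add atoms: none
Why: Hydride reduction takes the activating ester down to the C18 carbinol; alkenes, ether bridge and silyl ether are inert.

Step 13
Reactants: 22 diol
Product: 23 (1S,2R,4R,5S,6R,7S)-1-(iodomethyl)-6-endo-(prop-1-en-2-yl)-7-exo-(prop-2-enyl)-4-exo-R-8-oxabicyclo[3.2.1]octan-2-exo-ol
Conditions: I2, PPh3, imidazole, toluene, 80 °C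
Reagents that add atoms: iodine, II
Why: Appel-type iodination picks the primary alcohol (heat is needed because C18 is neopentylic), whereas the C9 alcohol is secondary, axial and flanked by the quaternary C10.

Step 14
Reactants: 23 iodo alcohol
Product: 24 acetate of 23 at the C9 oxygen
Conditions: Ac2O, DMAP, Et3N, CH2Cl2, rt
Reagents that add atoms: acetic anhydride, CC(=O)OC(C)=O
Why: DMAP-catalysed acetylation installs the C9 acetate while O6 is still masked as the bridge, so no hydroxyl differentiation is needed.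

Step 15
Reactants: 24 iodo acetate
Product: 25 (1S,5R,6S,7R,9R,11S in skeleton numbering) 9-acetoxy-1-allyl-6-hydroxy-5-isopropenyl-10-methylene-7-R-cycloheptane
Conditions: Zn dust (activated), EtOH, 78 °C
Reagents that add atoms: none
Why: Boord-type reductive elimination (the reverse of an iodoetherification); zinc reduces the C18–I bond and the β-oxygen leaves, which opens the bridge, frees the C6 hydroxyl with its configuration intact and places the alkene regiospecifically at C10=C18.

Step 16
Reactants: 25 cycloheptane triene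
Product: 26 triethylsilyl ether of the target at the tertiary alcohol
Conditions: second-generation Grubbs catalyst (5 mol %), CH2Cl2, 40 °C
Reagents that add atoms: none
Why: Ring-closing metathesis of the allyl and isopropenyl groups closes the trans-fused methylcyclopentene (C3=C4); the flanked 1,1-disubstituted C10=C18 and the hindered side-chain alkene should not take part.

Step 17
Reactants: 26 silyl ether
Product: 27 target CNP0312076.1
Conditions: HF·pyridine, pyridine, THF, 0 °C
Reagents that add atoms: none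
Why: Buffered fluoride desilylation frees the tertiary allylic alcohol without ionising it and without touching the acetate.

Compound list
1 | (S)-citronellic acid | OC(=O)C[C@@H](C)CCC=C(C)C | starting material
2 | (R)-4-benzyl-1,3-oxazolidin-2-one | O=C1N[C@H](Cc2ccccc2)CO1 | starting material
3 | (3S)-3,7-dimethyloct-6-enoic pivalic anhydride | CC(C)(C)C(=O)OC(=O)C[C@@H](C)CCC=C(C)C | intermediate
4 | (4R)-4-benzyl-3-[(3S)-3,7-dimethyloct-6-enoyl]-1,3-oxazolidin-2-one | O=C1OC[C@@H](Cc2ccccc2)N1C(=O)C[C@@H](C)CCC=C(C)C | intermediate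
5 | sodium Z-enolate of 4 | [Na+].[O-]/C(=C\[C@@H](C)CCC=C(C)C)N1C(=O)OC[C@H]1Cc1ccccc1 | intermediate
6 | tert-butyl (3R,4S)-3-{[(4R)-4-benzyl-2-oxo-1,3-oxazolidin-3-yl]carbonyl}-4,8-dimethylnon-7-enoate | O=C1OC[C@@H](Cc2ccccc2)N1C(=O)[C@H](CC(=O)OC(C)(C)C)[C@@H](C)CCC=C(C)C | intermediate
7 | tert-butyl (3R,4S)-3-(hydroxymethyl)-4,8-dimethylnon-7-enoate | OC[C@H](CC(=O)OC(C)(C)C)[C@@H](C)CCC=C(C)C | intermediate
8 | (4R)-4-[(2S)-6-methylhept-5-en-2-yl]oxolan-2-one | O=C1C[C@H]([C@@H](C)CCC=C(C)C)CO1 | intermediate
9 | (4R)-4-[(2S)-6-hydroxy-6-methyl-5-(phenylselanyl)heptan-2-yl]oxolan-2-one (both epimers at the selenium-bearing carbon) | O=C1C[C@H]([C@@H](C)CCC([Se]c2ccccc2)C(C)(C)O)CO1 | intermediate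
10 | selenoxide of 9 | O=C1C[C@H]([C@@H](C)CCC([Se](=O)c2ccccc2)C(C)(C)O)CO1 | intermediate
11 | (4R)-4-[(2S,4E)-6-hydroxy-6-methylhept-4-en-2-yl]oxolan-2-one | O=C1C[C@H]([C@@H](C)C/C=C/C(C)(C)O)CO1 | intermediate
12 | (4R)-4-[(2S,4E)-6-methyl-6-(triethylsilyloxy)hept-4-en-2-yl]oxolan-2-one | O=C1C[C@H]([C@@H](C)C/C=C/C(C)(C)O[Si](CC)(CC)CC)CO1 | intermediate
13 | ethyl (5R,6S,8E)-2-diazo-5-(hydroxymethyl)-6,10-dimethyl-3-oxo-10-(triethylsilyloxy)undec-8-enoate | CCOC(=O)C(=[N+]=[N-])C(=O)C[C@H]([C@@H](C)C/C=C/C(C)(C)O[Si](CC)(CC)CC)CO | intermediate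
14 | ethyl (5R,6S,8E)-2-diazo-5-formyl-6,10-dimethyl-3-oxo-10-(triethylsilyloxy)undec-8-enoate | CCOC(=O)C(=[N+]=[N-])C(=O)C[C@H]([C@@H](C)C/C=C/C(C)(C)O[Si](CC)(CC)CC)C=O | intermediate
15 | but-3-yn-2-one | CC(=O)C#C | starting material
16 | six-membered carbonyl ylide (C6=O(+)–C10(−), C9 ketone, C10 ester, R on C7) | CCOC(=O)[C-]1[O+]=C[C@@H]([C@@H](C)C/C=C/C(C)(C)O[Si](CC)(CC)CC)CC1=O | intermediate
17 | ethyl (1S,4R,5S)-6-acetyl-2-oxo-4-exo-R-8-oxabicyclo[3.2.1]oct-6-ene-1-carboxylate | CCOC(=O)[C@]12O[C@H](C(C(C)=O)=C1)[C@@H]([C@@H](C)C/C=C/C(C)(C)O[Si](CC)(CC)CC)CC2=O | intermediate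
18 | ethyl (1S,2R,4R,5S)-6-acetyl-2-exo-hydroxy-4-exo-R-8-oxabicyclo[3.2.1]oct-6-ene-1-carboxylate | CCOC(=O)[C@]12O[C@H](C(C(C)=O)=C1)[C@@H]([C@@H](C)C/C=C/C(C)(C)O[Si](CC)(CC)CC)C[C@H]2O | intermediate
19 | 7-exo-allyl adduct as trimethylsilyl enol ether (C5=C4) and C9 trimethylsilyl ether | CCOC(=O)[C@]12O[C@H](C(=C(C)O[Si](C)(C)C)[C@@H]1CC=C)[C@@H]([C@@H](C)C/C=C/C(C)(C)O[Si](CC)(CC)CC)C[C@H]2O[Si](C)(C)C | intermediate
20 | ethyl (1S,2R,4R,5S,6S,7S)-6-endo-acetyl-2-exo-hydroxy-7-exo-(prop-2-enyl)-4-exo-R-8-oxabicyclo[3.2.1]octane-1-carboxylate | CCOC(=O)[C@]12O[C@H]([C@@H](C(C)=O)[C@@H]1CC=C)[C@@H]([C@@H](C)C/C=C/C(C)(C)O[Si](CC)(CC)CC)C[C@H]2O | intermediate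
21 | ethyl (1S,2R,4R,5S,6R,7S)-2-exo-hydroxy-6-endo-(prop-1-en-2-yl)-7-exo-(prop-2-enyl)-4-exo-R-8-oxabicyclo[3.2.1]octane-1-carboxylate | CCOC(=O)[C@]12O[C@H]([C@@H](C(C)=C)[C@@H]1CC=C)[C@@H]([C@@H](C)C/C=C/C(C)(C)O[Si](CC)(CC)CC)C[C@H]2O | intermediate
22 | (1R,2R,4R,5S,6R,7S)-1-(hydroxymethyl)-6-endo-(prop-1-en-2-yl)-7-exo-(prop-2-enyl)-4-exo-R-8-oxabicyclo[3.2.1]octan-2-exo-ol | OC[C@]12O[C@H]([C@@H](C(C)=C)[C@@H]1CC=C)[C@@H]([C@@H](C)C/C=C/C(C)(C)O[Si](CC)(CC)CC)C[C@H]2O | intermediate
23 | (1S,2R,4R,5S,6R,7S)-1-(iodomethyl)-6-endo-(prop-1-en-2-yl)-7-exo-(prop-2-enyl)-4-exo-R-8-oxabicyclo[3.2.1]octan-2-exo-ol | IC[C@]12O[C@H]([C@@H](C(C)=C)[C@@H]1CC=C)[C@@H]([C@@H](C)C/C=C/C(C)(C)O[Si](CC)(CC)CC)C[C@H]2O | intermediate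
24 | C9 acetate of 23 | IC[C@]12O[C@H]([C@@H](C(C)=C)[C@@H]1CC=C)[C@@H]([C@@H](C)C/C=C/C(C)(C)O[Si](CC)(CC)CC)C[C@H]2OC(C)=O | intermediate
25 | 9-acetoxy-1-allyl-6-hydroxy-5-isopropenyl-10-methylene-7-R-cycloheptane (1S,5R,6S,7R,9R,11S, skeleton numbering) | C=C1[C@@H](CC=C)[C@H](C(C)=C)[C@@H](O)[C@@H]([C@@H](C)C/C=C/C(C)(C)O[Si](CC)(CC)CC)C[C@H]1OC(C)=O | intermediate
26 | triethylsilyl ether of the target (tertiary alcohol) | C=C1[C@H]2CC=C(C)[C@@H]2[C@@H](O)[C@@H]([C@@H](C)C/C=C/C(C)(C)O[Si](CC)(CC)CC)C[C@H]1OC(C)=O | intermediate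
27 | CNP0312076.1 | C=C1[C@H]2CC=C(C)[C@@H]2[C@@H](O)[C@@H]([C@@H](C)C/C=C/C(C)(C)O)C[C@H]1OC(C)=O | target

Total step count: 17. Longest linear sequence: 17 steps (from 1).

Steps most likely to fail:

Step 8. The ylide may decay before the alkyne traps it, by proton shift from C7 to C10, by capture by a second formyl group, or by carbene insertion into the C11–H bond. Fallback: the alkyne cycloaddition is replaced by an alkene cycloaddition followed by elimination. From 14 the same ylide is trapped with the doubly activated alkene (E)-4-(phenylsulfonyl)but-3-en-2-one. This is a much faster dipolarophile, and its sulfonyl-bearing carbon takes the place of the alkyne CH. The product is the saturated sulfone adduct F1, whose exo/endo mixture is of no consequence. DBU in CH2Cl2 then expels benzenesulfinate through the acetyl enolate, and the route is rejoined at 17.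

Step 9. Hydride may reach C9 from both faces (poor facial selectivity), because the concave endo side is not free either. Fallback: C9 is set by reagent control after the bridge is gone.
- Compound 23, carried on as the mixture of C9 epimers, is opened with Zn/EtOH as in step 15 to the diol F2.
- MnO2 oxidises only the allylic C9 alcohol, giving the α-methylene ketone F3.
- Corey–Bakshi–Shibata reduction ((S)-methyl oxazaborolidine, catecholborane, toluene, −78 °C, with C10 as the large and C8 as the small group) gives the 9R alcohol F4.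
- Ac2O/pyridine at 0 °C acetylates the open allylic alcohol in preference to the C6 alcohol, which is flanked by two branched carbons, and the route is rejoined at 25.

Step 10. Addition at the neopentylic C1 may be slow, so that 1,2-attack on the acetyl group or loss of the oxygen bridge from the enolate takes over. Fallback: the polar C–C bond formation is replaced by a radical allyl transfer. From 18, benzeneselenol (PhSeSePh, NaBH4, EtOH, then AcOH) adds to the enone from the exo face to give the β-seleno ketone F5. Keck allylation (allyltributylstannane, AIBN, benzene, 80 °C) of the derived C1 radical, again from the exo face, then gives 20.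

Further compounds
F1 | step 8 | ethyl 6-acetyl-2-oxo-7-(phenylsulfonyl)-4-exo-R-8-oxabicyclo[3.2.1]octane-1-carboxylate (C1 and C5 as mixture) | CCOC(=O)[C@]12O[C@H](C(C(C)=O)C1S(=O)(=O)c3ccccc3)[C@@H]([C@@H](C)C/C=C/C(C)(C)O[Si](CC)(CC)CC)CC2=O
F2 | step 9 | 1-allyl-5-isopropenyl-10-methylene-7-R-cycloheptane-6,9-diol (C9 epimer mixture) | C=C1[C@@H](CC=C)[C@H](C(C)=C)[C@@H](O)[C@@H]([C@@H](C)C/C=C/C(C)(C)O[Si](CC)(CC)CC)CC1O
F3 | step 9 | 1-allyl-6-hydroxy-5-isopropenyl-10-methylene-7-R-cycloheptan-9-one | C=C1[C@@H](CC=C)[C@H](C(C)=C)[C@@H](O)[C@@H]([C@@H](C)C/C=C/C(C)(C)O[Si](CC)(CC)CC)CC1=O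
F4 | step 9 | (9R)-1-allyl-5-isopropenyl-10-methylene-7-R-cycloheptane-6,9-diol | C=C1[C@@H](CC=C)[C@H](C(C)=C)[C@@H](O)[C@@H]([C@@H](C)C/C=C/C(C)(C)O[Si](CC)(CC)CC)C[C@H]1O
F5 | step 10 | ethyl 6-endo-acetyl-2-exo-hydroxy-7-exo-(phenylselanyl)-4-exo-R-8-oxabicyclo[3.2.1]octane-1-carboxylate | CCOC(=O)[C@]12O[C@H]([C@@H](C(C)=O)[C@@H]1[Se]c3ccccc3)[C@@H]([C@@H](C)C/C=C/C(C)(C)O[Si](CC)(CC)CC)C[C@H]2O
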